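The data were computed for an exercise, noise included.

| setting | oak | elm | north | south | east | north-east | south-east |
|---|---|---|---|---|---|---|---|
| substrate | 3 M | 3 M | 3.0 M | 3.0 M | 3.0 M | 3.0 M | 3.0 M |
| gas | 200 mM (held) | 200 mM (held) | 200 mM (held) | 200 mM (held) | 200 mM (held) | 200 mM (held) | 200 mM (held) |
| free catalyst | 1.3 mM | 14 mM | 1.5 mM | 4.5 mM | 20 mM | 3.0 mM | 6.0 mM |
| remark | run made earlier | run made earlier |  |  |  |  |  |
| time |  |  | 5.0 h | 5.0 h | 5.0 h | 5.0 h | 5.0 h |

- oak (time / h: target / %): 1.00: 6; 2.00: 11; 3.00: 15; 4.00: 17; 5.00: 21
- elm (time / h: target / %): 0.417: 12; 0.833: 17; 1.33: 28; 2.50: 46; 5.00: 47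

(each reading ± 1.5 percentage points)

- the flasks put in order of amount of target, in percent of the substrate charged, best first, at 5.0 h (north / south / east / north-east / south-east)
- the same order at 30 min (north / south / east / north-east / south-east)
- the amount of target, in percent of the substrate charged of the flask you put first, at 5.0 h
- the amount of target, in percent of the substrate charged of the flask you put last, at 5.0 h

- the numbers in the tables scatter with a standard deviation of 1.5 percentage points
- at the start none of the gas is in solution

1. Oak ended with 79.0% of its charge not seen as target. Elm read 46% at 2.50 h and 47% at 5.00 h, each with a scatter of 1.5 percentage points, and nothing was read between them.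

2. I wanted to know which flasks could reach elm's last reading, so I set two times side by side. One was the clock, 5.0 h. The other was my fill time: the hours a flask needs to reach elm's last reading at oak's yield per c(free catalyst) and hour. For south it came to 3.23 h, shorter than the clock.

3. North's fill time was 9.70 h, longer than the clock. So I reckoned north at the clock's share of that reading, 24.2%. North-east's fill time was 4.85 h, close to the clock. Beyond that, my reckoning put flasks at that reading and could not rank them. At 30 min I ranked them by c(free catalyst).

4. The forecast gave east > south-east > south > north-east > north at 5.0 h and east > south-east > south > north-east > north at 30 min. It put the top at 47% (44% to 53%) and the lowest at 24% (20% to 27%). Its ground for elm's stop was “this looks like a ceiling”.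

5. The flasks gave south > south-east > east > north-east > north at 5.0 h and east > south-east > south > north-east > north at 30 min. South stood first at 50.2%, above elm's last reading, east reached 43.1%, and north stood last at 23.4%.

    partner ⇌ dormant form (K = 23.0, k = 0.918 h⁻¹)
    substrate + catalyst intermediate B → catalyst intermediate C (k = 4950 L mol⁻¹ h⁻¹)
    partner + free catalyst → catalyst intermediate A (k = 2960 L mol⁻¹ h⁻¹)
    catalyst intermediate C → free catalyst + target (k = 763 h⁻¹)
    catalyst intermediate A ⇌ by-product + catalyst intermediate B (K = 6.80 M, k = 716 h⁻¹)
    target ⇌ isomer of the product (K = 1.50, k = 0.595 h⁻¹)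
    gas ⇌ partner, rate k7*(csat - [partner]) (kL = 5.22 h⁻¹)

6. South, with a fill time of 3.23 h, still held 2.68% of its substrate at 5.00 h. East held 0% then, with 56.9% as isomer of the product. The neighbour flask was south with 2.70 mM of free catalyst. Its fill time was 5.39 h, longer than the clock, so I reckoned 43.6%. It gave 37.2% of target, with 29% of its substrate left.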